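Count the nucleophile that has dissolved in this flask and the sum stays whole: it is free, in product, or protonated. While solid is left in this flask, each turn of the first step takes two of it, one into product and one to the acid set free, because the balance lies far to the protonated side.

    electrophile + nucleophile → acid set free + product (k1 = 0.0183 M⁻¹ s⁻¹)
    nucleophile + acid set free ⇌ protonated nucleophile, settled at all times (K2 = 3490 M⁻¹)
    solid nucleophile ⇌ nucleophile, rate k3*(cs3 - [nucleophile]) while solid is left; crystals form when [nucleophile] > cs3 (cs3 = 0.23 M, k3 = 0.00942 s⁻¹)

electrophile 0.50 M; solid nucleophile 0.500 M; time 2.0 min

- how much product there is at 2.0 min, in percent of the electrophile charged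
- concentration of nucleophile in solution at 2.0 min, in percent of saturation

So we measure free nucleophile as a fraction of saturation. Dissolving refills the gap at 0.57 min⁻¹, and the first step, counted double, empties at 1.10 min⁻¹ (pseudo-first-order while electrophile stands near its charge). Equal coefficients put the balance at half of saturation, and that is our zero. Here the drain is faster, so we carry the refill share, refill over refill plus drain, 34.0%, the fraction of saturation at which, in our reckoning with electrophile held at its charge, free nucleophile levels off.

In that reckoning it climbs with a time constant of about 0.601 min, so we reckon 32.8% of saturation at 2.0 min and 12.0% of the electrophile as product. Our count then takes 39.6% of the solid's charge, so solid remains.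

The forecast, from “each acid released ties up one dissolved nucleophile”, gives more on both, 14.6% and 47%.

The simulation gives 11.7% and 34.4%.

In this flask at 2.00 min, 88% of the electrophile is left, so the drain has fallen to 0.970 min⁻¹, still faster than the refill. The refill share then reads 37.0%, against 34.4% of saturation in the flask. A second flask has twice the dissolving coefficient, 1.14 min⁻¹, so its share is 50.7%, near half, and the same reckoning gives 19.9% product, where its run gives 18.6%.

The constants were drawn at random within sensible limits; the rest is arithmetic.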